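**Retrosynthetic overview**

1. Target 29 comes from the N-tosyl-tetrahydroisoquinoline 26 by detosylation, palladium-catalysed dehydrogenation and BCl3 dealkylation. The pyridine ring is aromatized last; until then the C1 and C3 centres make the two twists of the C7–C1' axis diastereomers.
2. The 8-OH and the 2'-CH3 of 26 both come from one C8–SiMe2–O–CH2–C2' bridge in 23 (Tamao–Fleming oxidation, then benzylic deoxygenation).
3. The strategy rests on the benzo ring C4a–C5–C6–C7–C8–C8a of the isoquinoline, which carries the fused nitrogen ring (C4a/C8a), the oxygen (C8) and the naphthyl group (C7) on adjacent carbons. It is cut into three alkynes (C4a≡C5, C6≡C7, C8≡C8a) held by the chain C1–N2–C3–C4 and by the silyl ether link, so one [2+2+2] cycloaddition (22 → 23) closes the benzene ring, the piperidine ring and the seven-membered bridge.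
4. Triyne 22 comes from silane 20 (aziridine opening by acetylide, then Mitsunobu inversion with a C-silylated butynol) and naphthylmethanol 13 (Stobbe benzannulation with bromine as blocking group, Sonogashira coupling).
5. Ring order: second naphthalene ring (step 3), then benzene ring + piperidine ring + oxasilepine bridge (step 13), then the pyridine ring by dehydrogenation (step 17).

Key step: step 13

Assumption: the target SMILES (free 5'-OH, 4'-OMe) carries no axis descriptor, so the axis is taken as M and the (1S,3S) series, with BINAP of the appropriate hand, is taken as the one that leads to it; if the bias of that series proves opposite, the enantiomeric C3/C4 building blocks are used with no other change. For one and the same twist the formal descriptor reads P in 23–25 (C2' bears CH2–O or CH2Br and outranks C8a') and M from 26 on.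

**Route**

Step 1
Reactants: 1 2-bromo-5-hydroxybenzaldehyde
Product: 2 2-bromo-5-isopropoxybenzaldehyde
Conditions: 2-bromopropane, K2CO3, DMF, 60 °C
Reagents that add atoms: 2-bromopropane, CC(C)Br
Why: Williamson ether synthesis on the phenoxide, to which the aldehyde and the aryl bromide are inert.

Step 2
Reactants: 2 2-bromo-5-isopropoxybenzaldehyde; 3 diethyl succinate
Product: 4 (E)-4-(2-bromo-5-isopropoxyphenyl)-3-(ethoxycarbonyl)but-3-enoic acid
Conditions: KOt-Bu, t-BuOH, reflux; then aq. HCl
Reagents that add atoms: none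
Why: Stobbe condensation (aldol addition, lactonization, base-induced opening of the paraconic ester) should give the (E)-alkylidene half-ester, in which the aryl group is cis to the CH2CO2H arm as the later ring closure requires.

Step 3
Reactants: 4 (E)-4-(2-bromo-5-isopropoxyphenyl)-3-(ethoxycarbonyl)but-3-enoic acid
Product: 5 ethyl 4-acetoxy-8-bromo-5-isopropoxy-2-naphthoate
Conditions: Ac2O, NaOAc, 140 °C
Reagents that add atoms: acetic anhydride, CC(=O)OC(C)=O
Why: Intramolecular Friedel–Crafts acylation through the mixed anhydride, enolization and O-acetylation (the ring-closing half of the Stobbe naphthol synthesis); with one ortho carbon blocked by bromine, closure can only occur next to the isopropoxy group, which fixes the 4,5-dioxygen pattern.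

Step 4
Reactants: 5 ethyl 4-acetoxy-8-bromo-5-isopropoxy-2-naphthoate
Product: 7 ethyl 4-hydroxy-5-isopropoxy-2-naphthoate, via ethyl 4-acetoxy-5-isopropoxy-2-naphthoate 6 (not isolated)
Conditions: H2 (1 atm), Pd/C (10 wt % Pd), Et3N, EtOH, rt; filter; K2CO3 (0.2 equiv), EtOH, rt
Reagents that add atoms: none
Why: Catalytic hydrogenolysis removes the blocking aryl bromide, and base-mediated ethanolysis of the activated aryl acetate frees the naphthol without changing the ethyl ester.

Step 5
Reactants: 7 ethyl 4-hydroxy-5-isopropoxy-2-naphthoate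
Product: 8 ethyl 1-bromo-4-hydroxy-5-isopropoxy-2-naphthoate
Conditions: NBS (1.0 equiv), MeCN, −20 → 0 °C
Reagents that add atoms: N-bromosuccinimide, O=C1CCC(=O)N1Br
Why: Electrophilic aromatic bromination directed by the free naphthol, the strongest donor present: the para (alpha) carbon C1 is expected to react before C3, which lies between OH and ester, and before the other ring, which has only an ether donor; any C3 isomer is removed here.

Step 6
Reactants: 8 ethyl 1-bromo-4-hydroxy-5-isopropoxy-2-naphthoate
Product: 9 ethyl 1-bromo-5-isopropoxy-4-methoxy-2-naphthoate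
Conditions: MeI, K2CO3, DMF, 40 °C
Reagents that add atoms: iodomethane, CI
Why: Williamson O-methylation of the naphtholate.

Step 7
Reactants: 9 ethyl 1-bromo-5-isopropoxy-4-methoxy-2-naphthoate; 10 ethynyltrimethylsilane
Product: 11 ethyl 5-isopropoxy-4-methoxy-1-[(trimethylsilyl)ethynyl]-2-naphthoate
Conditions: PdCl2(PPh3)2 (5 mol %), CuI (5 mol %), Et3N, DMF, 70 °C
Reagents that add atoms: none
Why: Sonogashira coupling, in which oxidative addition of zerovalent palladium into the C1–Br bond is helped by the ortho ester and the silyl cap prevents double coupling.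

Step 8
Reactants: 11 ethyl 5-isopropoxy-4-methoxy-1-[(trimethylsilyl)ethynyl]-2-naphthoate
Product: 13 (1-ethynyl-5-isopropoxy-4-methoxynaphthalen-2-yl)methanol, via trimethylsilyl-capped alkynyl alcohol 12 (not isolated)
Conditions: i-Bu2AlH (2.5 equiv), CH2Cl2, −78 → 0 °C; aq. work-up; K2CO3 (cat.), MeOH, rt
Reagents that add atoms: none
Why: Hydride reduction of the ester to the primary alcohol, followed by base-catalysed methanolysis of the alkynyl C–Si bond, which leaves the aryl ethers and the benzylic alcohol untouched.

Step 9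
Reactants: 14 (S)-2-methyl-1-tosylaziridine; 15 lithium acetylide ethylenediamine complex
Product: 16 (S)-4-methyl-N-(pent-4-yn-2-yl)benzenesulfonamide
Conditions: DMSO, 15 °C → rt; then H2O
Reagents that add atoms: none
Why: SN2 ring opening of the N-sulfonylaziridine by acetylide at the unsubstituted CH2, so the methyl-bearing centre (future C3) is not touched and stays (S).

Step 10
Reactants: 17 (R)-but-3-yn-2-ol
Product: 19 (R)-4-(dimethylsilyl)but-3-yn-2-ol, via O,C-bis(dimethylsilyl) derivative 18 (not isolated)
Conditions: n-BuLi (2.1 equiv), THF, −78 → 0 °C; Me2SiHCl (2.2 equiv), −78 °C → rt; then 1 M HCl, THF, 0 °C, short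
Reagents that add atoms: chlorodimethylsilane, C[SiH](C)Cl
Why: Double deprotonation and silylation at oxygen and at the alkyne terminus, then selective hydrolysis of the much more labile O–Si bond; the carbinol centre is not involved and stays (R).

Step 11
Reactants: 16 (S)-4-methyl-N-(pent-4-yn-2-yl)benzenesulfonamide; 19 (R)-4-(dimethylsilyl)but-3-yn-2-ol
Product: 20 N-[(S)-4-(dimethylsilyl)but-3-yn-2-yl]-4-methyl-N-[(S)-pent-4-yn-2-yl]benzenesulfonamide
Conditions: 1,1'-(azodicarbonyl)dipiperidine (ADDP, 1.5 equiv), PBu3 (1.5 equiv), toluene, 0 °C → rt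
Reagents that add atoms: none
Why: Mitsunobu N-alkylation with the ADDP/PBu3 redox pair, chosen because the N–H of the branched sulfonamide is only weakly acidic; SN2 displacement of the propargylic oxyphosphonium inverts (R) to (S) and so sets the future C1, and the neutral medium spares the Si–H bond.

Step 12
Reactants: 20 N-[(S)-4-(dimethylsilyl)but-3-yn-2-yl]-4-methyl-N-[(S)-pent-4-yn-2-yl]benzenesulfonamide; 13 (1-ethynyl-5-isopropoxy-4-methoxynaphthalen-2-yl)methanol
Product: 22 N-[(S)-4-({[1-ethynyl-5-isopropoxy-4-methoxynaphthalen-2-yl]methoxy}dimethylsilyl)but-3-yn-2-yl]-4-methyl-N-[(S)-pent-4-yn-2-yl]benzenesulfonamide (silicon-tethered triyne), via silyl bromide 21 (not isolated)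
Conditions: NBS (1.0 equiv), CH2Cl2, 0 °C; then 13, Et3N, DMAP (cat.), 0 °C → rt; pentane, filtration through Et3N-deactivated silica
Reagents that add atoms: none
Why: NBS converts the Si–H bond into Si–Br, which silylates the primary benzylic alcohol under amine base (ordinary silyl ether formation); the terminal alkynes do not react with NBS without silver or strong base, and the labile ether is kept away from acidic silica.

Step 13
Reactants: 22 silicon-tethered triyne
Product: 23 bridged cycloadduct: (1S,3S)-1,3-dimethyl-2-tosyl-1,2,3,4-tetrahydroisoquinoline whose C8 carries SiMe2 linked through O–CH2 to C2' of the 5'-isopropoxy-4'-methoxynaphthalen-1'-yl group on C7 (seven-membered oxasilepine across the axis; axis P)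
Conditions: [Rh(cod)2]BF4 (10 mol %), BINAP (10 mol %, antipode chosen to give the twist of 23), H2 then Ar (removal of cod), CH2Cl2, rt, slow addition of 22 (final 0.005 M)
Reagents that add atoms: none
Why: Monovalent rhodium freed from cod and bound by BINAP couples two alkynes of 22 oxidatively to a rhodacyclopentadiene, the third alkyne inserts, and reductive elimination releases the benzene ring with the new bonds C4a–C8a, C5–C6 and C7–C8; this is the fully intramolecular rhodium-catalysed [2+2+2] cycloaddition of a tethered triyne, a reaction type known with sulfonamide and silicon tethers and for biaryl formation. The benzene ring closes by the cyclotrimerization itself, the piperidine ring as the six-membered ring fused to the rhodacycle when the two nitrogen-linked alkynes couple (1,7-diyne mode), and the oxasilepine when the aryl alkyne held by the Si–O–CH2 link inserts intramolecularly. No stereocentre is formed; the new element is the C7–C1' axis, whose twist is set jointly by the BINAP antipode and the (1S) centre, whose pseudo-axial methyl next to the silicon is expected to push the bridge to the opposite face, and the two outcomes are diastereomers because of C1 and C3. Regiochemistry (naphthyl at C7, silicon at C8, hydrogen at C5 and C6) is needed and is fixed entirely by the two tethers. Intramolecular coupling must beat intermolecular coupling, which dilution with slow addition secures, and the Si–O link must survive, for which the neutral anhydrous medium at room temperature should suffice. Should the bridged biaryl prove torsionally mobile, the ratio becomes a thermodynamic one governed by the two centres and is frozen when the bridge is opened in step 14.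

Step 14
Reactants: 23 bridged cycloadduct
Product: 24 (1S,3S)-7-[2-(hydroxymethyl)-5-isopropoxy-4-methoxynaphthalen-1-yl]-1,3-dimethyl-2-tosyl-1,2,3,4-tetrahydroisoquinolin-8-ol (axis P)
Conditions: KF, KHCO3, H2O2 (30 % aq.), THF/MeOH 1:1, rt → 40 °C
Reagents that add atoms: hydrogen peroxide, OO
Why: Tamao–Fleming oxidation: fluoride and peroxide add to the alkoxysilane, the aryl group migrates from silicon to oxygen with retention at C8, and hydrolysis frees the phenol and the benzylic alcohol; opening the bridge raises the rotation barrier, so the twist is fixed from here on and a minor atropo-diastereomer is removed by chromatography at this stage.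

Step 15
Reactants: 24 (1S,3S)-7-[2-(hydroxymethyl)-5-isopropoxy-4-methoxynaphthalen-1-yl]-1,3-dimethyl-2-tosyl-1,2,3,4-tetrahydroisoquinolin-8-ol
Product: 26 (1S,3S)-7-(5-isopropoxy-4-methoxy-2-methylnaphthalen-1-yl)-1,3-dimethyl-2-tosyl-1,2,3,4-tetrahydroisoquinolin-8-ol (axis M), via benzylic bromide 25 (not isolated)
Conditions: PPh3, CBr4, CH2Cl2, 0 °C; evaporate; LiBHEt3 (excess), THF, −78 → 0 °C
Reagents that add atoms: none
Why: Appel bromination acts on the primary benzylic alcohol and not on the hindered, non-ionized phenol, and the benzylic bromide is reduced at once by SN2 hydride transfer from LiBHEt3, which should be faster than ring closure by the phenoxide.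

Step 16
Reactants: 26 (1S,3S)-7-(5-isopropoxy-4-methoxy-2-methylnaphthalen-1-yl)-1,3-dimethyl-2-tosyl-1,2,3,4-tetrahydroisoquinolin-8-ol
Product: 27 (1S,3S)-7-(5-isopropoxy-4-methoxy-2-methylnaphthalen-1-yl)-1,3-dimethyl-1,2,3,4-tetrahydroisoquinolin-8-ol (axis M)
Conditions: SmI2 (6 equiv), pyrrolidine, H2O, THF, rt, short
Reagents that add atoms: none
Why: Single-electron reductive cleavage of the N–S bond by divalent samarium activated by amine and water (sulfonamide deprotection), fast enough at room temperature to spare the aryl ethers and the naphthalene.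

Step 17
Reactants: 27 (1S,3S)-7-(5-isopropoxy-4-methoxy-2-methylnaphthalen-1-yl)-1,3-dimethyl-1,2,3,4-tetrahydroisoquinolin-8-ol
Product: 28 7-(5-isopropoxy-4-methoxy-2-methylnaphthalen-1-yl)-1,3-dimethylisoquinolin-8-ol (axis M)
Conditions: Pd/C (10 wt % Pd, high loading), toluene, 110 °C, Ar stream
Reagents that add atoms: none
Why: Catalytic dehydrogenation over palladium aromatizes the nitrogen ring with loss of two H2 and erases the C1 and C3 centres; the axis, flanked by OH, methyl and the peri ring, is expected to hold at this temperature for the short time needed, which is to be checked on a chiral phase.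

Step 18
Reactants: 28 7-(5-isopropoxy-4-methoxy-2-methylnaphthalen-1-yl)-1,3-dimethylisoquinolin-8-ol
Product: 29 7-(5-hydroxy-4-methoxy-2-methylnaphthalen-1-yl)-1,3-dimethylisoquinolin-8-ol (axis M; target)
Conditions: BCl3 (4 equiv), CH2Cl2, −78 → 0 °C; then MeOH, aq. NaHCO3
Reagents that add atoms: none
Why: Lewis acid ether cleavage: BCl3 removes the secondary isopropyl group through the isopropyl cation/chloride pathway much faster than the methyl group, so at low temperature only the 5'-hydroxyl is freed.

**Compound list**

1 | 2-bromo-5-hydroxybenzaldehyde | O=Cc1cc(O)ccc1Br | starting material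
2 | 2-bromo-5-isopropoxybenzaldehyde | CC(C)Oc1ccc(Br)c(C=O)c1 | intermediate
3 | diethyl succinate | CCOC(=O)CCC(=O)OCC | starting material
4 | (E)-4-(2-bromo-5-isopropoxyphenyl)-3-(ethoxycarbonyl)but-3-enoic acid | CCOC(=O)/C(CC(=O)O)=C/c1cc(OC(C)C)ccc1Br | intermediate
5 | ethyl 4-acetoxy-8-bromo-5-isopropoxy-2-naphthoate | CCOC(=O)c1cc(OC(C)=O)c2c(OC(C)C)ccc(Br)c2c1 | intermediate
6 | ethyl 4-acetoxy-5-isopropoxy-2-naphthoate | CCOC(=O)c1cc(OC(C)=O)c2c(OC(C)C)cccc2c1 | intermediate
7 | ethyl 4-hydroxy-5-isopropoxy-2-naphthoate | CCOC(=O)c1cc(O)c2c(OC(C)C)cccc2c1 | intermediate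
8 | ethyl 1-bromo-4-hydroxy-5-isopropoxy-2-naphthoate | CCOC(=O)c1cc(O)c2c(OC(C)C)cccc2c1Br | intermediate
9 | ethyl 1-bromo-5-isopropoxy-4-methoxy-2-naphthoate | CCOC(=O)c1cc(OC)c2c(OC(C)C)cccc2c1Br | intermediate
10 | ethynyltrimethylsilane | C#C[Si](C)(C)C | starting material
11 | ethyl 5-isopropoxy-4-methoxy-1-[(trimethylsilyl)ethynyl]-2-naphthoate | CCOC(=O)c1cc(OC)c2c(OC(C)C)cccc2c1C#C[Si](C)(C)C | intermediate
12 | {5-isopropoxy-4-methoxy-1-[(trimethylsilyl)ethynyl]naphthalen-2-yl}methanol | C[Si](C)(C)C#Cc1c(CO)cc(OC)c2c(OC(C)C)cccc12 | intermediate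
13 | (1-ethynyl-5-isopropoxy-4-methoxynaphthalen-2-yl)methanol | C#Cc1c(CO)cc(OC)c2c(OC(C)C)cccc12 | intermediate
14 | (S)-2-methyl-1-tosylaziridine | C[C@H]1CN1S(=O)(=O)c1ccc(C)cc1 | starting material
15 | lithium acetylide ethylenediamine complex | [Li+].[C-]#C.NCCN | starting material
16 | (S)-4-methyl-N-(pent-4-yn-2-yl)benzenesulfonamide | C#CC[C@H](C)NS(=O)(=O)c1ccc(C)cc1 | intermediate
17 | (R)-but-3-yn-2-ol | C#C[C@@H](C)O | starting material
18 | (R)-{[4-(dimethylsilyl)but-3-yn-2-yl]oxy}dimethylsilane | C[C@@H](O[SiH](C)C)C#C[SiH](C)C | intermediate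
19 | (R)-4-(dimethylsilyl)but-3-yn-2-ol | C[C@@H](O)C#C[SiH](C)C | intermediate
20 | N-[(S)-4-(dimethylsilyl)but-3-yn-2-yl]-4-methyl-N-[(S)-pent-4-yn-2-yl]benzenesulfonamide | C#CC[C@H](C)N(S(=O)(=O)c1ccc(C)cc1)[C@@H](C)C#C[SiH](C)C | intermediate
21 | N-[(S)-4-(bromodimethylsilyl)but-3-yn-2-yl]-4-methyl-N-[(S)-pent-4-yn-2-yl]benzenesulfonamide | C#CC[C@H](C)N(S(=O)(=O)c1ccc(C)cc1)[C@@H](C)C#C[Si](C)(C)Br | intermediate
22 | silicon-tethered triyne, (S,S) at the future C1 and C3 | C#CC[C@H](C)N(S(=O)(=O)c1ccc(C)cc1)[C@@H](C)C#C[Si](C)(C)OCc1cc(OC)c2c(OC(C)C)cccc2c1C#C | intermediate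
23 | silyl-ether-bridged N-tosyl-naphthyltetrahydroisoquinoline, (1S,3S), axis P | C[C@H]1Cc2ccc3-c4c(CO[Si](C)(C)c3c2[C@H](C)N1S(=O)(=O)c1ccc(C)cc1)cc(OC)c1c(OC(C)C)cccc41 | intermediate
24 | (1S,3S)-7-[2-(hydroxymethyl)-5-isopropoxy-4-methoxynaphthalen-1-yl]-1,3-dimethyl-2-tosyl-1,2,3,4-tetrahydroisoquinolin-8-ol, axis P | C[C@H]1Cc2ccc(-c3c(CO)cc(OC)c4c(OC(C)C)cccc34)c(O)c2[C@H](C)N1S(=O)(=O)c1ccc(C)cc1 | intermediate
25 | (1S,3S)-7-[2-(bromomethyl)-5-isopropoxy-4-methoxynaphthalen-1-yl]-1,3-dimethyl-2-tosyl-1,2,3,4-tetrahydroisoquinolin-8-ol, axis P | C[C@H]1Cc2ccc(-c3c(CBr)cc(OC)c4c(OC(C)C)cccc34)c(O)c2[C@H](C)N1S(=O)(=O)c1ccc(C)cc1 | intermediate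
26 | (1S,3S)-7-(5-isopropoxy-4-methoxy-2-methylnaphthalen-1-yl)-1,3-dimethyl-2-tosyl-1,2,3,4-tetrahydroisoquinolin-8-ol, axis M | C[C@H]1Cc2ccc(-c3c(C)cc(OC)c4c(OC(C)C)cccc34)c(O)c2[C@H](C)N1S(=O)(=O)c1ccc(C)cc1 | intermediate
27 | (1S,3S)-7-(5-isopropoxy-4-methoxy-2-methylnaphthalen-1-yl)-1,3-dimethyl-1,2,3,4-tetrahydroisoquinolin-8-ol, axis M | C[C@H]1Cc2ccc(-c3c(C)cc(OC)c4c(OC(C)C)cccc34)c(O)c2[C@H](C)N1 | intermediate
28 | 7-(5-isopropoxy-4-methoxy-2-methylnaphthalen-1-yl)-1,3-dimethylisoquinolin-8-ol, axis M | COc1cc(C)c(-c2ccc3cc(C)nc(C)c3c2O)c2cccc(OC(C)C)c12 | intermediate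
29 | 7-(5-hydroxy-4-methoxy-2-methylnaphthalen-1-yl)-1,3-dimethylisoquinolin-8-ol, axis M | COc1cc(C)c(-c2ccc3cc(C)nc(C)c3c2O)c2cccc(O)c12 | target

**Step count**

Total step count: 18. Longest linear sequence: 15 steps (steps 1–8, then 12–18).

**Steps most likely to fail**

Step 13. Intermolecular coupling of the two terminal alkynes may outrun insertion of the third, crowded alkyne, or the cycle may stall at a rhodacycle, and the silyl ether link may be lost to adventitious hydrolysis. Fallback: setting out from 22, the cyclization is run in a different manifold, with one equivalent of CpCo(CO)2 in boiling xylene under irradiation. A monovalent cobalt centre assembles the three alkynes stoichiometrically through a cobaltacyclopentadiene, a mode known for silicon-tethered triynes. No chiral ligand is present, so the twist is left to the C1/C3 centres and to chromatographic separation of the atropo-diastereomers after step 14. The fallback returns to the route at 23 and makes no compound outside the list (F0).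

Step 11. The crowded, weakly acidic N–H of 16 may be alkylated too slowly, so that the activated alcohol is consumed by elimination or by the reduced azo reagent, and the propargylic oxyphosphonium may ionize with partial loss of configuration. Fallback: setting out from 19, the alcohol is converted (MsCl, Et3N, CH2Cl2, −20 °C) into (R)-4-(dimethylsilyl)but-3-yn-2-yl methanesulfonate F1. F1 is displaced with inversion by the pre-formed sodium salt of 16 (NaH, DMF, 0 °C → rt). This is a plain SN2 alkylation of a sulfonamide anion by a propargylic sulfonate and returns to the route at 20.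

Step 15. The neighbouring C8 hydroxyl may attack the activated benzylic carbon and close a six-membered benzylic aryl ether across the axis, which consumes material and lets the axis turn freely. Fallback: setting out from 23, the order of events is changed so that silicon masks the phenol during the deoxygenation.
- LiAlH4 (THF, 0 °C → rt) reduces the Si–O bond and should give (1S,3S)-8-(dimethylsilyl)-7-[2-(hydroxymethyl)-5-isopropoxy-4-methoxynaphthalen-1-yl]-1,3-dimethyl-2-tosyl-1,2,3,4-tetrahydroisoquinoline F2. The atropo-diastereomers are separated at this point.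
- MsCl/Et3N converts F2 into the benzylic methanesulfonate F3.
- LiBHEt3 reduces F3 to (1S,3S)-8-(dimethylsilyl)-7-(5-isopropoxy-4-methoxy-2-methylnaphthalen-1-yl)-1,3-dimethyl-2-tosyl-1,2,3,4-tetrahydroisoquinoline F4.
- Tamao–Fleming oxidation of the aryl hydrosilane F4 (KF, KHCO3, H2O2, THF/MeOH, 50 °C) returns to the route at 26.

Further compounds
F0 | step 13 | none | none
F1 | step 11 | (R)-4-(dimethylsilyl)but-3-yn-2-yl methanesulfonate | C[C@@H](OS(C)(=O)=O)C#C[SiH](C)C
F2 | step 15 | (1S,3S)-8-(dimethylsilyl)-7-[2-(hydroxymethyl)-5-isopropoxy-4-methoxynaphthalen-1-yl]-1,3-dimethyl-2-tosyl-1,2,3,4-tetrahydroisoquinoline | C[C@H]1Cc2ccc(-c3c(CO)cc(OC)c4c(OC(C)C)cccc34)c([SiH](C)C)c2[C@H](C)N1S(=O)(=O)c1ccc(C)cc1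
F3 | step 15 | {1-[(1S,3S)-8-(dimethylsilyl)-1,3-dimethyl-2-tosyl-1,2,3,4-tetrahydroisoquinolin-7-yl]-5-isopropoxy-4-methoxynaphthalen-2-yl}methyl methanesulfonate | C[C@H]1Cc2ccc(-c3c(COS(C)(=O)=O)cc(OC)c4c(OC(C)C)cccc34)c([SiH](C)C)c2[C@H](C)N1S(=O)(=O)c1ccc(C)cc1
F4 | step 15 | (1S,3S)-8-(dimethylsilyl)-7-(5-isopropoxy-4-methoxy-2-methylnaphthalen-1-yl)-1,3-dimethyl-2-tosyl-1,2,3,4-tetrahydroisoquinoline | C[C@H]1Cc2ccc(-c3c(C)cc(OC)c4c(OC(C)C)cccc34)c([SiH](C)C)c2[C@H](C)N1S(=O)(=O)c1ccc(C)cc1
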